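**Retrosynthetic overview**
1. Target 23 comes from 22 by hydrogenolysis of the benzyl ester on C1 and the benzyl ether on O-2 of ring B (the heptyl salicylate ring).
2. Key disconnection: ring A (the orsellinoyl ring; C1' carries the ester carbonyl C7', C2' and C4' carry hydroxyls, C6' carries the methyl) has the oxygen pattern of a folded tetraketide. 22 is therefore cut at the depside bond O-4(ring B)–C7' and at the ring bond C1'–C6', giving phenol 18 and diketo-dioxinone 8. C7', which sits between two ortho substituents in the arene, is esterified as a ketene carbon before ring A exists.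
3. Phenol 18 comes from benzyl 2,4-dihydroxy-6-heptylbenzoate 15 by 4-O-allylation, 2-O-benzylation and deallylation. Ring B of 15 is made by the same thermolysis, capture and aldol sequence from heptyl diketo-dioxinone 11 and benzyl alcohol.
4. 8 and 11 both come from the isolated allyl keto-ester dioxinone 6 by magnesium-mediated C-acylation (acetyl chloride or octanoyl chloride 9) and decarboxylative deallylation. 6 comes from 2,2,6-trimethyl-4H-1,3-dioxin-4-one 4 and allyl malonyl chloride 3, itself made from Meldrum's acid 1.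
5. Ring order: ring B first (step 5), ring A last (step 9).

Key step: step 9

Remark: the target has no stereocentre, so no configuration has to be set; polyketone intermediates are drawn as keto tautomers although they will be largely enolized.

**Route**

Step 1
Reactants: 1 2,2-dimethyl-1,3-dioxane-4,6-dione (Meldrum's acid)
Product: 3 prop-2-en-1-yl 3-chloro-3-oxopropanoate, via allyl hydrogen malonate 2 (not isolated)
Conditions: allyl alcohol (1.0 equiv), PhMe, 100 °C; concentrate; (COCl)2, DMF (cat.), CH2Cl2, 0 °C to rt
Reagents that add atoms: allyl alcohol, C=CCO; oxalyl chloride, O=C(Cl)C(=O)Cl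
Why: Ring-opening alcoholysis of Meldrum's acid by allyl alcohol with loss of acetone stops at the malonic half ester 2, and chlorination of that acid with oxalyl chloride under DMF catalysis (Vilsmeier-type activation) gives the acid chloride with only gaseous by-products.

Step 2
Reactants: 3 prop-2-en-1-yl 3-chloro-3-oxopropanoate; 4 2,2,6-trimethyl-4H-1,3-dioxin-4-one
Product: 6 prop-2-en-1-yl 4-(2,2-dimethyl-4-oxo-4H-1,3-dioxin-6-yl)-3-oxobutanoate, via lithium dienolate 5 (not isolated)
Conditions: 4, LiN(SiMe3)2, THF, −78 °C; 3 (0.5 equiv), −78 °C; aq NH4Cl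
Reagents that add atoms: none
Why: Crossed Claisen condensation in its vinylogous form: the extended dienolate 5 is acylated at its exocyclic γ-carbon by the acid chloride, and the excess of enolate takes up the acidic proton of the β-keto ester product so that a second acylation is suppressed.

Step 3
Reactants: 6 prop-2-en-1-yl 4-(2,2-dimethyl-4-oxo-4H-1,3-dioxin-6-yl)-3-oxobutanoate
Product: 8 6-(2,4-dioxopentyl)-2,2-dimethyl-4H-1,3-dioxin-4-one, via acetylated keto ester 7 (not isolated)
Conditions: MgCl2, pyridine, CH2Cl2, 0 °C; AcCl, 0 °C to rt; aq NH4Cl; then Pd(PPh3)4 (cat.), morpholine, THF, 0 °C to rt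
Reagents that add atoms: acetyl chloride, CC(=O)Cl
Why: Magnesium-mediated soft-enolization C-acylation (Rathke conditions) places the acetyl group on the carbon between the ketone and the allyl ester, where MgCl2 chelation of the β-keto ester makes the proton acidic enough for pyridine, and Tsuji–Trost deallylation by zerovalent palladium with morpholine as allyl acceptor then frees the β-keto acid, which loses CO2 at room temperature to give the diketo-dioxinone.

Step 4
Reactants: 6 prop-2-en-1-yl 4-(2,2-dimethyl-4-oxo-4H-1,3-dioxin-6-yl)-3-oxobutanoate; 9 octanoyl chloride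
Product: 11 6-(2,4-dioxoundecyl)-2,2-dimethyl-4H-1,3-dioxin-4-one, via octanoylated keto ester 10 (not isolated)
Conditions: MgCl2, pyridine, CH2Cl2, 0 °C; 9, 0 °C to rt; aq NH4Cl; then Pd(PPh3)4 (cat.), morpholine, THF, 0 °C to rt
Reagents that add atoms: none
Why: The same magnesium-mediated C-acylation and Tsuji–Trost deallylation–decarboxylation as in step 3, here with the C8 acid chloride 9 that brings in the heptyl chain of ring B.

Step 5
Reactants: 11 6-(2,4-dioxoundecyl)-2,2-dimethyl-4H-1,3-dioxin-4-one
Product: 15 benzyl 2,4-dihydroxy-6-heptylbenzoate, via acylketene 12 (not isolated), via benzyl trioxotetradecanoate 13 (not isolated), via aldol adduct 14 (not isolated)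
Conditions: BnOH (1.1 equiv), PhMe, 110 °C; then K2CO3, iPrOH/CH2Cl2, rt; then HCl, MeOH, rt
Reagents that add atoms: benzyl alcohol, OCc1ccccc1
Why: Retro-hetero-Diels–Alder loss of acetone gives acylketene 12, benzyl alcohol adds to it, and carbonate-promoted 6-enolexo aldol addition of the C2 carbanion of 13 to the C7 ketone followed by acid dehydration aromatizes to ring B, which is the ordinary primary-alcohol case of the diketo-dioxinone thermolysis, capture and aromatization sequence.

Step 6
Reactants: 15 benzyl 2,4-dihydroxy-6-heptylbenzoate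
Product: 16 benzyl 6-heptyl-2-hydroxy-4-(prop-2-en-1-yloxy)benzoate
Conditions: allyl bromide (1.05 equiv), K2CO3, acetone, reflux
Reagents that add atoms: allyl bromide, C=CCBr
Why: Williamson etherification: the 2-hydroxyl is held in a six-membered hydrogen bond to the ester carbonyl and is less acidic, so a weak base and one equivalent of halide should alkylate only the 4-hydroxyl.

Step 7
Reactants: 16 benzyl 6-heptyl-2-hydroxy-4-(prop-2-en-1-yloxy)benzoate
Product: 17 benzyl 2-(benzyloxy)-6-heptyl-4-(prop-2-en-1-yloxy)benzoate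
Conditions: BnBr, K2CO3, DMF, 60 °C
Reagents that add atoms: benzyl bromide, BrCc1ccccc1
Why: Williamson etherification in a dipolar aprotic solvent with heating breaks the chelate and benzylates the remaining 2-hydroxyl, while the allyl ether and the benzyl ester are inert to carbonate in dry DMF.

Step 8
Reactants: 17 benzyl 2-(benzyloxy)-6-heptyl-4-(prop-2-en-1-yloxy)benzoate
Product: 18 benzyl 2-(benzyloxy)-6-heptyl-4-hydroxybenzoate
Conditions: Pd(PPh3)4 (cat.), morpholine, THF, rt
Reagents that add atoms: none
Why: Tsuji–Trost deallylation: zerovalent palladium ionizes the aryl allyl ether to a π-allyl complex and the phenoxide, morpholine takes up the allyl group irreversibly, and the benzyl ether and benzyl ester are not touched.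

Step 9
Reactants: 8 6-(2,4-dioxopentyl)-2,2-dimethyl-4H-1,3-dioxin-4-one; 18 benzyl 2-(benzyloxy)-6-heptyl-4-hydroxybenzoate
Product: 22 benzyl 2-(benzyloxy)-4-[(2,4-dihydroxy-6-methylbenzoyl)oxy]-6-heptylbenzoate, via acylketene 19 (not isolated), via aryl trioxooctanoate 20 (not isolated), via aldol adduct 21 (not isolated)
Conditions: 8 (1.3 equiv), PhMe, 110 °C; then Et3N, CH2Cl2, 0 °C to rt; then CF3CO2H, rt
Reagents that add atoms: none
Why: At 110 °C diketo-dioxinone 8 loses acetone by retro-[4+2] fragmentation to acylketene 19, and the only free hydroxyl of 18 (O-4 of ring B; O-2 is benzylated) adds across the ketene through a six-centre hydrogen-bonded transition state, so the future di-ortho-substituted carbonyl C7' is esterified while it is still an unhindered sp carbon. The closest known reaction type is the thermolysis of diketo-dioxinones with capture by an alcohol and aromatization to resorcylates, a laboratory form of the polyketide aldol cyclization; a phenol as the capturing hydroxyl is the less common variant. Ring A then closes by a 6-(enolexo)-exo-trig aldol addition of the C2 carbanion of aryl trioxooctanoate 20 (activated by the C3 ketone and the aryl ester) to the C7 methyl ketone, which forms the C1'–C6' bond and gives aldol adduct 21. Trifluoroacetic acid dehydrates 21 and the two remaining ring ketones enolize to the arene; the two stereocentres of 21 disappear here, so no stereocontrol is needed. The selectivity needed is C2-to-C7 aldol closure over the two paths that expel the aryloxide of 18 (lactonization by the C5 enol oxygen to a 4-hydroxy-2-pyranone, and Claisen closure of C6 onto C1 to an acylphloroglucinol) and over acid-promoted dehydration of the open triketone to a 4-pyranone. It should be secured by the acidity the aryl ester confers on C2–H, by a tertiary amine in an aprotic medium free of chelating metal ions and nucleophilic alcohols, and by adding acid only after the carbon–carbon bond has formed.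

Step 10
Reactants: 22 benzyl 2-(benzyloxy)-4-[(2,4-dihydroxy-6-methylbenzoyl)oxy]-6-heptylbenzoate
Product: 23 4-[(2,4-dihydroxy-6-methylbenzoyl)oxy]-6-heptyl-2-hydroxybenzoic acid
Conditions: H2 (1 atm), 10% Pd/C, EtOAc, rt
Reagents that add atoms: none
Why: Heterogeneous hydrogenolysis cleaves both benzylic C–O bonds (ester and ether) at room temperature, while the aryl ester of the depside and the arenes are not reduced and the non-alcoholic solvent excludes transesterification.

**Compound list**
1 | 2,2-dimethyl-1,3-dioxane-4,6-dione (Meldrum's acid) | CC1(C)OC(=O)CC(=O)O1 | starting material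
2 | 3-oxo-3-(prop-2-en-1-yloxy)propanoic acid (allyl hydrogen malonate) | C=CCOC(=O)CC(=O)O | intermediate
3 | prop-2-en-1-yl 3-chloro-3-oxopropanoate (allyl malonyl chloride) | C=CCOC(=O)CC(=O)Cl | intermediate
4 | 2,2,6-trimethyl-4H-1,3-dioxin-4-one | CC1=CC(=O)OC(C)(C)O1 | starting material
5 | lithium 2,2-dimethyl-6-methylidene-6H-1,3-dioxin-4-olate (lithium dienolate of 4) | C=C1C=C(O[Li])OC(C)(C)O1 | intermediate
6 | prop-2-en-1-yl 4-(2,2-dimethyl-4-oxo-4H-1,3-dioxin-6-yl)-3-oxobutanoate | C=CCOC(=O)CC(=O)CC1=CC(=O)OC(C)(C)O1 | intermediate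
7 | prop-2-en-1-yl 2-acetyl-4-(2,2-dimethyl-4-oxo-4H-1,3-dioxin-6-yl)-3-oxobutanoate | C=CCOC(=O)C(C(C)=O)C(=O)CC1=CC(=O)OC(C)(C)O1 | intermediate
8 | 6-(2,4-dioxopentyl)-2,2-dimethyl-4H-1,3-dioxin-4-one | CC(=O)CC(=O)CC1=CC(=O)OC(C)(C)O1 | intermediate
9 | octanoyl chloride | CCCCCCCC(=O)Cl | starting material
10 | prop-2-en-1-yl 2-[(2,2-dimethyl-4-oxo-4H-1,3-dioxin-6-yl)acetyl]-3-oxodecanoate | C=CCOC(=O)C(C(=O)CCCCCCC)C(=O)CC1=CC(=O)OC(C)(C)O1 | intermediate
11 | 6-(2,4-dioxoundecyl)-2,2-dimethyl-4H-1,3-dioxin-4-one | CCCCCCCC(=O)CC(=O)CC1=CC(=O)OC(C)(C)O1 | intermediate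
12 | tetradec-1-ene-1,3,5,7-tetrone (acylketene from 11) | CCCCCCCC(=O)CC(=O)CC(=O)C=C=O | intermediate
13 | benzyl 3,5,7-trioxotetradecanoate | CCCCCCCC(=O)CC(=O)CC(=O)CC(=O)OCc1ccccc1 | intermediate
14 | benzyl 2-heptyl-2-hydroxy-4,6-dioxocyclohexane-1-carboxylate (mixture of stereoisomers and tautomers) | CCCCCCCC1(O)CC(=O)CC(=O)C1C(=O)OCc1ccccc1 | intermediate
15 | benzyl 2,4-dihydroxy-6-heptylbenzoate | CCCCCCCc1cc(O)cc(O)c1C(=O)OCc1ccccc1 | intermediate
16 | benzyl 6-heptyl-2-hydroxy-4-(prop-2-en-1-yloxy)benzoate | CCCCCCCc1cc(OCC=C)cc(O)c1C(=O)OCc1ccccc1 | intermediate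
17 | benzyl 2-(benzyloxy)-6-heptyl-4-(prop-2-en-1-yloxy)benzoate | CCCCCCCc1cc(OCC=C)cc(OCc2ccccc2)c1C(=O)OCc1ccccc1 | intermediate
18 | benzyl 2-(benzyloxy)-6-heptyl-4-hydroxybenzoate | CCCCCCCc1cc(O)cc(OCc2ccccc2)c1C(=O)OCc1ccccc1 | intermediate
19 | oct-1-ene-1,3,5,7-tetrone (acylketene from 8) | CC(=O)CC(=O)CC(=O)C=C=O | intermediate
20 | 3-(benzyloxy)-4-[(benzyloxy)carbonyl]-5-heptylphenyl 3,5,7-trioxooctanoate | CC(=O)CC(=O)CC(=O)CC(=O)Oc1cc(CCCCCCC)c(C(=O)OCc2ccccc2)c(OCc2ccccc2)c1 | intermediate
21 | 3-(benzyloxy)-4-[(benzyloxy)carbonyl]-5-heptylphenyl 2-hydroxy-2-methyl-4,6-dioxocyclohexane-1-carboxylate (mixture of stereoisomers and tautomers) | CC1(O)CC(=O)CC(=O)C1C(=O)Oc1cc(CCCCCCC)c(C(=O)OCc2ccccc2)c(OCc2ccccc2)c1 | intermediate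
22 | benzyl 2-(benzyloxy)-4-[(2,4-dihydroxy-6-methylbenzoyl)oxy]-6-heptylbenzoate | CCCCCCCc1cc(OC(=O)c2c(C)cc(O)cc2O)cc(OCc2ccccc2)c1C(=O)OCc1ccccc1 | intermediate
23 | 4-[(2,4-dihydroxy-6-methylbenzoyl)oxy]-6-heptyl-2-hydroxybenzoic acid | CCCCCCCc1cc(OC(=O)c2c(C)cc(O)cc2O)cc(O)c1C(=O)O | target

**Step count**
Total steps: 10. Longest linear sequence: 9 steps (1, 2, 4, 5, 6, 7, 8, 9, 10).

**Steps most likely to fail**

Step 9. Capture of the acylketene by the electron-poor phenol may be outrun by capture through the enol oxygen of the ketene's own chain. Once the aryl ester exists, expulsion of the aryloxide by lactonization or Claisen closure may also outrun the carbon–carbon aldol closure. The fallback sets out from phenol 18 and brings ring A in preformed. Purchased methyl 2,4-dihydroxy-6-methylbenzoate (COC(=O)c1c(C)cc(O)cc1O) would be benzylated (BnBr, K2CO3, DMF) to methyl 2,4-bis(benzyloxy)-6-methylbenzoate F1 and saponified (KOH, DMSO/H2O, 90 °C) to 2,4-bis(benzyloxy)-6-methylbenzoic acid F2. This acid would be joined to 18 through its mixed anhydride with trifluoroacetic anhydride (PhMe, rt), the classical depside esterification, to give benzyl 2-(benzyloxy)-4-{[2,4-bis(benzyloxy)-6-methylbenzoyl]oxy}-6-heptylbenzoate F3. Hydrogenolysis of F3 under the conditions of step 10 removes all four benzyl groups and comes back to the route at target 23.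

Step 3. Acylation may go to oxygen or to the methylene next to the dioxinone ring instead of the keto ester carbon. The diketo-dioxinone may also be degraded by morpholine during the deallylation (enaminone formation or retro-Claisen loss of the acetyl group). The fallback sets out from dioxinone 4 and avoids the keto ester and the amine altogether. Lithium dienolate 5 (LiN(SiMe3)2, THF, −78 °C) would be acetylated with acetyl chloride (0.5 equiv) to 2,2-dimethyl-6-(2-oxopropyl)-4H-1,3-dioxin-4-one F4. Double deprotonation with LiN(iPr)2 (2.2 equiv, THF, −78 °C) would give its dilithium dianion F5. Claisen-type acylation of the terminal carbon of this dianion by N-methoxy-N-methylacetamide (−78 to −20 °C, then aq HCl) comes back to the route at diketo-dioxinone 8.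

Step 6. Site selectivity may be lost once carbonate breaks the chelate of the 2-hydroxyl, leading to alkylation at both oxygens or at ring carbon. The fallback sets out from resorcylate 15 and changes the temporary group and the way the benzyl ether is made. The bulky chloride iPr3SiCl with imidazole (DMF, 0 °C) should silylate only the unchelated 4-hydroxyl to give benzyl 6-heptyl-2-hydroxy-4-[(triisopropylsilyl)oxy]benzoate F6. Base-free Mitsunobu etherification (BnOH, PPh3, diisopropyl azodicarboxylate, THF) would give benzyl 2-(benzyloxy)-6-heptyl-4-[(triisopropylsilyl)oxy]benzoate F7. Bu4NF buffered with AcOH (THF, 0 °C) comes back to the route at phenol 18.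

**Further compounds**
F1 | step 9 | methyl 2,4-bis(benzyloxy)-6-methylbenzoate | COC(=O)c1c(C)cc(OCc2ccccc2)cc1OCc1ccccc1
F2 | step 9 | 2,4-bis(benzyloxy)-6-methylbenzoic acid | Cc1cc(OCc2ccccc2)cc(OCc2ccccc2)c1C(=O)O
F3 | step 9 | benzyl 2-(benzyloxy)-4-{[2,4-bis(benzyloxy)-6-methylbenzoyl]oxy}-6-heptylbenzoate | CCCCCCCc1cc(OC(=O)c2c(C)cc(OCc3ccccc3)cc2OCc2ccccc2)cc(OCc2ccccc2)c1C(=O)OCc1ccccc1
F4 | step 3 | 2,2-dimethyl-6-(2-oxopropyl)-4H-1,3-dioxin-4-one | CC(=O)CC1=CC(=O)OC(C)(C)O1
F5 | step 3 | dilithium 3-(2,2-dimethyl-4-oxido-6H-1,3-dioxin-6-ylidene)prop-1-en-2-olate (dianion of F4) | C=C(O[Li])C=C1C=C(O[Li])OC(C)(C)O1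
F6 | step 6 | benzyl 6-heptyl-2-hydroxy-4-[(triisopropylsilyl)oxy]benzoate | CCCCCCCc1cc(O[Si](C(C)C)(C(C)C)C(C)C)cc(O)c1C(=O)OCc1ccccc1
F7 | step 6 | benzyl 2-(benzyloxy)-6-heptyl-4-[(triisopropylsilyl)oxy]benzoate | CCCCCCCc1cc(O[Si](C(C)C)(C(C)C)C(C)C)cc(OCc2ccccc2)c1C(=O)OCc1ccccc1
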